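## Retrosynthetic overview
1. The D ring (13-OH, 16-ene) closes by an intramolecular Ni/Cr vinyl-bromide addition to a C13 ketone. That ketone sits in a C8 enone obtained by Birch dearomatisation of the anisole ring C, and a Sakurai 2-bromoallylation places C15–C16–C17 on C8.
2. Ring B closes by Rh-carbenoid insertion of an aryl diazoacetate into C5–H of a rigid 19,20-lactone.
3. The C10 quaternary centre and the 19→20 lactone come from Rh-catalysed 1,4-arylation of a 3-(BnOCH2) enone, followed by hydrogenolysis and lactonisation.
4. Ring A comes from Birch reductive methylation of 3,5-dimethoxybenzoic acid.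
5. Rings form in the order A, lactone, B, C (dearomatised), D.

Assumptions: the C4 acid can be resolved as an amine salt; the hindered bridged lactone survives the Birch conditions; the C6 ester and C2 hydroxyl reach their natural configurations as argued in the "Why" lines.

## Route

**Step 1**
Reactants: 1 (3,5-dimethoxybenzoic acid)
Product: 2 (3,5-dimethoxy-1-methylcyclohexa-2,5-diene-1-carboxylic acid)
Conditions: Li, NH3(l), THF, t-BuOH (1 equiv), −78 °C; then MeI
Reagents that add atoms: MeI, CI
Why: Carboxylate-directed Birch reductive alkylation dearomatises the ring and sets the C4 quaternary carbon (Me, CO2H). The product is a symmetric bis(enol ether), i.e. a masked cyclohexane-1,3-dione.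

**Step 2**
Reactants: 2
Product: 3 ((±)-5-carboxy-3-methoxy-5-methylcyclohex-2-en-1-one)
Conditions: 1 M HCl (aq), THF, 0 °C → rt
Reagents that add atoms: water, O
Why: Hydrolysis of one enol ether, then isomerisation to the vinylogous ester, differentiates the two formerly equivalent ring arms (C10 ketone versus C2 methoxy enol ether) and makes C4 stereogenic. Reaction type: enol-ether hydrolysis.

**Step 3**
Reactants: 3
Product: 4 (enantiopure 3, configuration as drawn)
Conditions: 1-phenylethylamine (0.5 equiv, antipode chosen to crystallise with (R)-4), EtOAc/EtOH, recrystallise the salt; then 1 M HCl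
Reagents that add atoms: none (the resolving amine is removed)
Why: Classical resolution through diastereomeric ammonium salts fixes the absolute configuration at C4, which relays all later stereochemistry.

**Step 4**
Reactants: 5 (tributyltin hydride), 6 (benzyl chloromethyl ether)
Product: 7 ((benzyloxymethyl)tributylstannane)
Conditions: Bu3SnH, LDA, THF, 0 °C; then ClCH2OBn, −78 °C → rt
Reagents that add atoms: none beyond the numbered reactants
Why: The stannyl anion alkylates the chloromethyl ether to give Still's hydroxymethyl-anion precursor.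

**Step 5**
Reactants: 4, 7
Product: 8 (5-carboxy-3-(benzyloxymethyl)-5-methylcyclohex-2-en-1-one)
Conditions: n-BuLi (3.5 equiv), THF, −78 °C (gives LiCH2OBn); add 4 as its lithium carboxylate, −78 → 0 °C; then 3 M HCl, rt
Reagents that add atoms: water, O
Why: 1,2-Addition to the vinylogous-ester carbonyl followed by acid gives the Stork–Danheiser transposition. This installs C20 as CH2OBn on C10 and converts C2 into the enone carbonyl; C4 is unchanged.

**Step 6**
Reactants: 8
Product: 9 (methyl ester of 8)
Conditions: TMSCHN2, MeOH/PhMe, 0 °C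
Reagents that add atoms: TMSCHN2, C[Si](C)(C)C=[N+]=[N-] (adds CH3)
Why: Esterification (Arndt–Eistert-type methylation); the C19 methyl ester will later serve as the lactone acyl donor.

**Step 7**
Reactants: 10 (2-bromo-5-methoxyphenylacetic acid)
Product: 11 (its tert-butyl ester)
Conditions: isobutylene, cat. H2SO4, CH2Cl2, rt (sealed tube)
Reagents that add atoms: isobutylene, C=C(C)C (adds C4H8)
Why: A tert-butyl ester is chosen because it survives the Birch reduction and the KOH arylation.

**Step 8**
Reactants: 11, 12 (B2pin2)
Product: 13 (2-(CH2CO2tBu)-4-methoxyphenyl-Bpin)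
Conditions: Pd(dppf)Cl2 (3 mol%), KOAc, dioxane, 90 °C
Reagents that add atoms: none beyond reactant 12
Why: Miyaura borylation. The boron-bearing carbon becomes C9, the ortho CH2CO2tBu carbon becomes C6/C7, and OMe sits para to C9 (future C13).

**Step 9**
Reactants: 9, 13
Product: 14 (β-quaternary ketone bearing the aryl, CH2OBn and the ester)
Conditions: [Rh(cod)Cl]2 (3 mol%), chiral diene ligand matched to the substrate, KOH (aq), dioxane, 90 °C
Reagents that add atoms: none
Why: Hayashi–Miyaura 1,4-arylation of a β,β-disubstituted enone creates the C10 quaternary centre. The aryl adds anti to the axial C4 ester, so CH2OBn (C20) ends up 1,3-diaxial and cis to the CO2Me (C19).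

**Step 10**
Reactants: 14
Product: 15 (primary alcohol)
Conditions: H2 (1 atm), 10% Pd/C, EtOAc, rt
Reagents that add atoms: none (H2 adds only hydrogen)
Why: Hydrogenolysis of the benzyl ether leaves the tert-butyl ester, methyl ester, ketone and arene untouched.

**Step 11**
Reactants: 15
Product: 16 (19,20-lactone)
Conditions: TsOH·H2O (10 mol%), PhMe, 80 °C, remove MeOH
Reagents that add atoms: none
Why: Intramolecular transesterification between the cis-diaxial CH2OH and CO2Me closes the bridged δ-lactone. This locks ring A as a chair with C19 and C20 axial and C9 equatorial.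

**Step 12**
Reactants: 16
Product: 17 (aryl diazoacetate)
Conditions: p-ABSA, DBU, MeCN, 0 °C → rt
Reagents that add atoms: p-ABSA, CC(=O)Nc1ccc(cc1)S(=O)(=O)N=[N+]=[N-] (transfers N2)
Why: Regitz/Davies diazo transfer at the benzylic tert-butyl acetate CH2, which is more acidic than the ketone α-CH2 groups.

**Step 13**
Reactants: 17
Product: 18 (tricyclic aromatic lactone ketone)
Conditions: Rh2(esp)2 (1 mol%), CH2Cl2, 40 °C
Reagents that add atoms: none (N2 is lost)
Why: Proposed new method: donor/acceptor Rh-carbenoid 1,5-C–H insertion (closest known reaction: Davies-type intramolecular indane-forming insertion). The carbenoid sits on the ortho carbon of the exo aryl on C10. C1–H is deactivated (α to the C2 ketone) and C20–H is deactivated (α-acyloxy), leaving the C5 methylene as the reactive site. Insertion with retention forms the five-membered ring B trans-fused, because C6 must be equatorial on the bridged chair and an axial C6 would clash with the axial C1/C3 hydrogens. The ester ends anti to C4, giving C5 and C6 their natural configurations.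

**Step 14**
Reactants: 18
Product: 19 (C2 alcohol, 1-methoxy-1,4-diene on ring C)
Conditions: Li, NH3(l), THF, t-BuOH (10 equiv), −78 °C; NH4Cl quench
Reagents that add atoms: none (H only)
Why: Birch dearomatisation of the alkyl-anisole ring gives the 2,5-diene with the tetrasubstituted C8=C9 alkene, the same pattern as estradiol methyl ether. The same reduction converts the C2 ketone by dissolving-metal reduction to the thermodynamic equatorial (up) alcohol, the natural 2-OH configuration. The tert-butyl ester survives.

**Step 15**
Reactants: 19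
Product: 20 (C13 enone, C14=C8, C9–H)
Conditions: (CO2H)2 (aq), THF, rt; then TsOH·H2O, CH2Cl2, rt
Reagents that add atoms: water, O
Why: Enol-ether hydrolysis and acid-catalysed β,γ→α,β isomerisation. Protonation at C9 occurs from the top face, anti to the axial C20, giving 9-H up.

**Step 16**
Reactants: 20, 21 (2-bromo-3-(trimethylsilyl)propene)
Product: 22 (C8 quaternary, 2-bromoallyl)
Conditions: TiCl4 (3 equiv), CH2Cl2, −78 °C
Reagents that add atoms: none beyond reactant 21
Why: Hosomi–Sakurai conjugate allylation of the β,β-disubstituted enone. Cis-fusion of rings B and C dictates attack cis to 9-H, setting C15 up. The extra TiCl4 covers the free C2 hydroxyl.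

**Step 17**
Reactants: 22
Product: 23 (tert-butyl ester of the target)
Conditions: CrCl2 (8 equiv), NiCl2 (2 mol%), DMF, 23 °C
Reagents that add atoms: none
Why: Intramolecular Nozaki–Hiyama–Kishi vinyl-bromide addition to the C13 ketone closes the bicyclo[3.2.1] D ring. The bridge fixes the configuration at C13 and installs the 16-ene. The ester, lactone and free OH are tolerated.

**Step 18**
Reactants: 23
Product: 24 (gibberellin A98)
Conditions: TFA, CH2Cl2, 0 °C
Reagents that add atoms: none
Why: Acidolysis of the tert-butyl ester releases the C7 acid. The bridgehead tertiary allylic alcohol, exocyclic alkene, lactone and 2-OH are stable.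

## Compound list
1 | 3,5-dimethoxybenzoic acid | COc1cc(OC)cc(C(=O)O)c1 | starting material
2 | 3,5-dimethoxy-1-methylcyclohexa-2,5-diene-1-carboxylic acid | COC1=CC(C)(C(=O)O)C=C(OC)C1 | intermediate
3 | (±)-5-carboxy-3-methoxy-5-methylcyclohex-2-en-1-one | COC1=CC(=O)CC(C)(C(=O)O)C1 | intermediate
4 | enantiopure 3 | COC1=CC(=O)C[C@](C)(C(=O)O)C1 | intermediate
5 | tributyltin hydride | CCCC[SnH](CCCC)CCCC | starting material
6 | benzyl chloromethyl ether | ClCOCc1ccccc1 | starting material
7 | (benzyloxymethyl)tributylstannane | CCCC[Sn](CCCC)(CCCC)COCc1ccccc1 | intermediate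
8 | 5-carboxy-3-(benzyloxymethyl)-5-methylcyclohex-2-en-1-one | O=C1C=C(COCc2ccccc2)C[C@](C)(C(=O)O)C1 | intermediate
9 | methyl ester of 8 | O=C1C=C(COCc2ccccc2)C[C@](C)(C(=O)OC)C1 | intermediate
10 | 2-bromo-5-methoxyphenylacetic acid | COc1ccc(Br)c(CC(=O)O)c1 | starting material
11 | tert-butyl 2-bromo-5-methoxyphenylacetate | COc1ccc(Br)c(CC(=O)OC(C)(C)C)c1 | intermediate
12 | bis(pinacolato)diboron | CC1(C)OB(OC1(C)C)B1OC(C)(C)C(C)(C)O1 | starting material
13 | aryl-Bpin | COc1ccc(B2OC(C)(C)C(C)(C)O2)c(CC(=O)OC(C)(C)C)c1 | intermediate
14 | arylated ketone | O=C1C[C@@](COCc2ccccc2)(c3c(CC(=O)OC(C)(C)C)cc(OC)cc3)C[C@](C)(C(=O)OC)C1 | intermediate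
15 | hydroxymethyl ester | O=C1C[C@@](CO)(c3c(CC(=O)OC(C)(C)C)cc(OC)cc3)C[C@](C)(C(=O)OC)C1 | intermediate
16 | 19,20-lactone | O=C1C[C@]2(c3c(CC(=O)OC(C)(C)C)cc(OC)cc3)COC(=O)[C@](C)(C1)C2 | intermediate
17 | aryl diazoacetate | O=C1C[C@]2(c3c(C(=[N+]=[N-])C(=O)OC(C)(C)C)cc(OC)cc3)COC(=O)[C@](C)(C1)C2 | intermediate
18 | tricyclic aromatic lactone ketone | COc1ccc2c(c1)[C@@H](C(=O)OC(C)(C)C)[C@H]1[C@]23COC(=O)[C@]1(C)CC(=O)C3 | intermediate
19 | Birch diene, C2 alcohol | COC1=CCC2=C(C1)[C@@H](C(=O)OC(C)(C)C)[C@H]1[C@]23COC(=O)[C@]1(C)C[C@@H](O)C3 | intermediate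
20 | C13 enone | O=C1C=C2[C@@H](C(=O)OC(C)(C)C)[C@H]3[C@]4(COC(=O)[C@]3(C)C[C@@H](O)C4)[C@@H]2CC1 | intermediate
21 | 2-bromo-3-(trimethylsilyl)propene | C=C(Br)C[Si](C)(C)C | starting material
22 | C8-(2-bromoallyl) ketone | O=C1C[C@]2(CC(Br)=C)[C@@H](C(=O)OC(C)(C)C)[C@H]3[C@]4(COC(=O)[C@]3(C)C[C@@H](O)C4)[C@@H]2CC1 | intermediate
23 | tert-butyl ester of GA98 | C=C1C[C@]23C[C@@]1(O)CC[C@H]2[C@]12COC(=O)[C@](C)(C[C@@H](O)C1)[C@H]2[C@@H]3C(=O)OC(C)(C)C | intermediate
24 | gibberellin A98 | C=C1C[C@]23C[C@@]1(O)CC[C@H]2[C@]12COC(=O)[C@](C)(C[C@@H](O)C1)[C@H]2[C@@H]3C(=O)O | target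

## Step count
Total steps: 18. Longest linear sequence: 15 steps (steps 1, 2, 3, 5, 6, 9–18).

## Three steps most likely to fail
1. **Step 13 (carbenoid C–H insertion at C5).** It could insert at C1/C20 or give the cis-fused ring.
   Fallback that changes the approach: alkylate 3 at C5 with tert-butyl bromoacetate before the Stork–Danheiser step, use an ortho-bromoaryl boronate in the Rh arylation, close ring B by Pd-catalysed intramolecular ester α-arylation, and set C5/C6 by base equilibration.
2. **Step 14 (Birch in the presence of the bridged lactone).** The lactone could be reduced or the ketone could pinacol-couple.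
   Fallback: demethylate the aryl ether with NaSEt, partially hydrogenate the phenol over Rh to the cyclohexanone, dehydrogenate with IBX to give 20, and reduce the C2 ketone with Na/i-PrOH to the equatorial alcohol.
3. **Step 9 (hindered Rh 1,4-arylation with the desired diastereoselectivity).**
   Fallback: add aryllithium to the vinylogous ester 3 (Stork–Danheiser) to give a 3-aryl enone, then reduce C19 to CH2OH, form its bromomethyl ether and run an alkoxymethyl-radical 6-exo cyclisation onto C10, and oxidise the resulting cyclic ether to the lactone with RuO4.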